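I began from a one-step world, where left-handed substrate and reagent keep reacting while both stand in the flask, and the larch run did not behave so.

all flasks: left-handed substrate 0.30 M; right-handed substrate 0.30 M

| charge | reagent | free catalyst | temperature | remark | time |
|---|---|---|---|---|---|
| larch | 0.33 M | 15 mM | 70 °C | run made earlier |  |
| red | 0.330 M | 7.5 mM | 70 °C |  | 8.0 min |
| amber | 0.330 M | 7.5 mM | 40 °C |  | 8.0 min |
| teal | 0.330 M | 7.5 mM | 100 °C |  | 8.0 min |
| ochre | 0.330 M | 7.5 mM | 10 °C |  | 8.0 min |

larch run (percent of the left-handed substrate and right-handed substrate together charged)

| time / s | left-handed product / % |
|---|---|
| 10.0 | 27.0 |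
| 15.0 | 30.6 |
| 25.0 | 33.2 |
| 50.0 | 34.1 |

(standard deviation of a reading: 0.5 percentage points)

- free catalyst is single-handed; left-handed substrate and right-handed substrate are mirror images of each other, charged as a racemate, each of them at the stated concentration
- the earlier runs do not show what temperature does; that part of a forecast is a guess
- no earlier run changes the charge of free catalyst; that part of a forecast is a guess

* the flask that comes out highest in amount of left-handed product, in percent of the left-handed substrate and right-handed substrate together charged, or "all alike" when all lie within 1.5 percentage points (red / amber / teal / ochre / all alike)
* left-handed product at the end, in percent of the left-handed substrate and right-handed substrate together charged, red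
* left-handed product at the end, in percent of the left-handed substrate and right-handed substrate together charged, amber
* left-handed product at the end, in percent of the left-handed substrate and right-handed substrate together charged, teal
* left-handed product at the end, in percent of the left-handed substrate and right-handed substrate together charged, ochre

In larch the left-handed substrate allowed 50.0% of left-handed product and the reagent 55.0%, yet the readings crept from 33.2% at 25.0 s to 34.1% at 50.0 s, and by that last reading 31.8% of the left-handed charge was still unreacted.

I read this as a fading rate. Suppose the left-handed fraction falls pseudo-first-order, with reagent taken as steady and a rate constant proportional to free catalyst, and free catalyst decays first-order; then the integral is closed, and at fixed temperature the logarithm of charged over remaining fraction climbs to a ceiling proportional to the catalyst charge. I called that ceiling the dose, and the plateau reading gave 1.15. The first reading then gave a fading constant of 0.113 s⁻¹, a half-life of 6.12 s. That returned 30.4% at 15.0 s, against the reading of 30.6%.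

Red holds half the catalyst of larch at the same temperature, and its 8.0 min is far longer than that half-life. My dose for red was therefore 0.573, or 21.8% of left-handed product. Temperature was a guess, and I put no number on it.

The forecast named amber highest, with red 34.1%, amber 34.5%, teal 33.6% and ochre 20%, reasoning “Assuming catalyst death is not the cause”. For red my figure was lower.

The flasks gave red 26.4%, amber 42.5%, teal 10.9% and ochre 38.0%, and amber came out highest.

    reagent ⇌ dormant form (K = 0.790, k = 0.110 s⁻¹, Ea = 72.0 kJ mol⁻¹, ΔH = 10.0 kJ mol⁻¹)
    reagent + free catalyst + right-handed substrate → free catalyst + right-handed product (k = 0.270 L² mol⁻² s⁻¹, Ea = 37.0 kJ mol⁻¹)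
    reagent + free catalyst + left-handed substrate → free catalyst + left-handed product (k = 18.0 L² mol⁻² s⁻¹, Ea = 38.0 kJ mol⁻¹)
    free catalyst → spent catalyst (k = 0.00460 s⁻¹, Ea = 82.0 kJ mol⁻¹)
    (constants at 40 °C)

In red the left-handed step ran while free catalyst lasted: at 4.00 min free catalyst stood at 0% and left-handed product at 26.4%, the same as at 80.0 min. In ochre free catalyst still stood at 92.5% at 8.00 min, and left-handed product went on to 48.6% by 80.0 min. Red's dose came to 0.750, which is 0.654 of the dose read from larch, where the ratio of the catalyst charges is 0.500.

I took the dose to one more flask, like amber but with 1.3 M of reagent. If the dose goes with the reagent charge, amber's dose of 1.90 scales to 7.47, or 50.0% of left-handed product. That flask gave 50.0% of left-handed product, with left-handed substrate at 0%.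

(The numbers in the tables were computed for an exercise; scatter was added.)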